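**Retrosynthetic overview**
1. The two tiglate esters go on last: target 21 ⇐ diol 18 ⇐ bis-silyl ether 17; the acylating agent is tiglic anhydride 20, made from tiglic acid 19.
2. Feature and key disconnection: C2 of the 2,3-dihydrobenzofuran bears the α-carbon of a propenal, so C2 is the β-carbon of that enal. Bond O1–C2 is therefore an oxa-Michael bond and the exocyclic C=CH2 is an α-methylenation; both are made in one flask from phenol enal 13 and formaldehyde 14 with one secondary amine.
3. 13 ⇐ terminal alkene 11 + crotonaldehyde 12 (cross-metathesis); 11 ⇐ aldehyde 6 by Re-face vinylation with methyl(vinyl)zinc 8, silylation and O-deallylation.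
4. 6 ⇐ 3'-bromo-4'-hydroxyacetophenone 1 by O-allylation, asymmetric transfer hydrogenation (side-chain centre), silylation and bromine–lithium exchange/formylation.
5. Ring order: the benzene ring is bought; the dihydrofuran ring (O1, C2, C3, C3a, C7a) is the only ring formed, in step 10.

Key step: step 10

Remark: TBS = tert-butyldimethylsilyl; ring atoms carry 1-benzofuran numbering; 2,3-trans is assumed to be the more stable arrangement of the two substituents on the dihydrofuran ring.

**Route**

Step 1
Reactants: 1 3'-bromo-4'-hydroxyacetophenone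
Product: 2 1-[3-bromo-4-(prop-2-en-1-yloxy)phenyl]ethan-1-one
Conditions: allyl bromide, K2CO3, acetone, reflux
Reagents that add atoms: allyl bromide, C=CCBr
Why: Williamson ether synthesis on the acidic para-acyl phenol should give clean O-allylation and installs a phenol protecting group that can later be removed without acid, fluoride or hydrogen.

Step 2
Reactants: 2 1-[3-bromo-4-(prop-2-en-1-yloxy)phenyl]ethan-1-one
Product: 3 (1R)-1-[3-bromo-4-(prop-2-en-1-yloxy)phenyl]ethan-1-ol
Conditions: RuCl[(R,R)-TsDPEN](p-cymene) (1 mol%; TsDPEN = N-tosyl-1,2-diphenylethylenediamine), HCO2H/Et3N 5:2, 30 °C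
Reagents that add atoms: none
Why: Noyori asymmetric transfer hydrogenation of an aryl methyl ketone, in which the (R,R)-catalyst should deliver hydride to the face that gives the (R)-carbinol, and the irreversible formic acid system avoids erosion with the electron-rich arene.

Step 3
Reactants: 3 (1R)-1-[3-bromo-4-(prop-2-en-1-yloxy)phenyl]ethan-1-ol
Product: 4 {(1R)-1-[3-bromo-4-(prop-2-en-1-yloxy)phenyl]ethoxy}(tert-butyl)dimethylsilane
Conditions: TBSCl, imidazole, DMF, rt
Reagents that add atoms: tert-butyldimethylsilyl chloride, CC(C)(C)[Si](C)(C)Cl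
Why: Imidazole-mediated silylation of a secondary benzylic alcohol proceeds at oxygen without touching the C–O stereocentre and gives an ether that tolerates organolithium and organozinc reagents.

Step 4
Reactants: 4 {(1R)-1-[3-bromo-4-(prop-2-en-1-yloxy)phenyl]ethoxy}(tert-butyl)dimethylsilane
Product: 6 5-[(1R)-1-(TBSO)ethyl]-2-(prop-2-en-1-yloxy)benzaldehyde, via aryllithium 5 (not isolated)
Conditions: n-BuLi, THF, −78 °C; DMF, −78 → −40 °C; aq. NH4Cl
Reagents that add atoms: N,N-dimethylformamide, CN(C)C=O
Why: Bromine–lithium exchange followed by formylation of the aryllithium with DMF is fast at −78 °C, where the ortho-allyloxy aryllithium should neither cyclise onto the allyl group nor deprotonate the benzylic silyl ether.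

Step 5
Reactants: 7 vinylmagnesium bromide
Product: 8 ethenyl(methyl)zinc [methyl(vinyl)zinc]
Conditions: MeZnCl (2.0 M in THF, 1.0 equiv), toluene, 0 °C → rt; 1,4-dioxane, filtration under argon; filtrate (toluene with THF as minor cosolvent) titrated and used at once
Reagents that add atoms: methylzinc chloride, C[Zn]Cl
Why: Transmetallation of the Grignard reagent with an alkylzinc halide gives the mixed diorganozinc with one vinyl group per zinc, and precipitation of the magnesium halide as its dioxane complex removes the Lewis acid that would promote uncatalysed addition in step 6.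

Step 6
Reactants: 6 5-[(1R)-1-(TBSO)ethyl]-2-(prop-2-en-1-yloxy)benzaldehyde; 8 ethenyl(methyl)zinc
Product: 9 (1R)-1-{5-[(1R)-1-(TBSO)ethyl]-2-(prop-2-en-1-yloxy)phenyl}prop-2-en-1-ol
Conditions: 8 (1.5 equiv), (2R)-3-exo-morpholinoisoborneol [(+)-MIB] (10 mol%), toluene (THF as minor cosolvent), −20 → 0 °C; aq. NH4Cl
Reagents that add atoms: none
Why: Amino-alcohol-catalysed (ligand-accelerated) addition of an alkenyl(alkyl)zinc to an aryl aldehyde, in which the sp2 group transfers far faster than the methyl group and the (2R)-ligand is expected to send the vinyl group to the Re face of the formyl group and so set the new carbinol as R (O > aryl > vinyl) under catalyst control, independent of the remote centre.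

Step 7
Reactants: 9 (1R)-1-{5-[(1R)-1-(TBSO)ethyl]-2-(prop-2-en-1-yloxy)phenyl}prop-2-en-1-ol
Product: 10 tert-butyl{[(1R)-1-{5-[(1R)-1-(TBSO)ethyl]-2-(prop-2-en-1-yloxy)phenyl}prop-2-en-1-yl]oxy}dimethylsilane
Conditions: TBSCl, imidazole, DMF, 40 °C
Reagents that add atoms: tert-butyldimethylsilyl chloride, CC(C)(C)[Si](C)(C)Cl
Why: Silylation under basic, Lewis-acid-free conditions protects the benzylic–allylic alcohol without ionising it, so neither racemisation nor allylic transposition should occur.

Step 8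
Reactants: 10 tert-butyl{[(1R)-1-{5-[(1R)-1-(TBSO)ethyl]-2-(prop-2-en-1-yloxy)phenyl}prop-2-en-1-yl]oxy}dimethylsilane
Product: 11 2-[(1R)-1-(TBSO)prop-2-en-1-yl]-4-[(1R)-1-(TBSO)ethyl]phenol
Conditions: Pd(PPh3)4 (5 mol%), morpholine, THF, rt
Reagents that add atoms: none
Why: Tsuji–Trost-type deallylation, in which zerovalent palladium ionises only the aryl allyl ether (phenoxide as leaving group) and morpholine traps the allyl fragment, while the secondary allylic silyl ether is no leaving group and both silyl ethers stay.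

Step 9
Reactants: 11 2-[(1R)-1-(TBSO)prop-2-en-1-yl]-4-[(1R)-1-(TBSO)ethyl]phenol; 12 crotonaldehyde
Product: 13 (2E,4R)-4-(TBSO)-4-{5-[(1R)-1-(TBSO)ethyl]-2-hydroxyphenyl}but-2-enal
Conditions: second-generation Hoveyda–Grubbs catalyst RuCl2(H2IMes)(=CH-C6H4-2-OiPr) (5 mol%; H2IMes = 1,3-dimesitylimidazolidin-2-ylidene), 12 (5 equiv), CH2Cl2, 40 °C
Reagents that add atoms: none
Why: Olefin cross-metathesis of the terminal alkene with an excess of the electron-poor enal should give the E-enal with loss of propene, and the neutral medium tolerates the free phenol and should keep 13 from cyclising.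

Step 10
Reactants: 13 (2E,4R)-4-(TBSO)-4-{5-[(1R)-1-(TBSO)ethyl]-2-hydroxyphenyl}but-2-enal; 14 formaldehyde
Product: 17 2-{(2R,3S)-3-(TBSO)-5-[(1R)-1-(TBSO)ethyl]-2,3-dihydro-1-benzofuran-2-yl}prop-2-enal, via ring-closed aldehyde 15 (not isolated), via Mannich base 16 (not isolated)
Conditions: (R)-2-[diphenyl(trimethylsilyloxy)methyl]pyrrolidine (20 mol%), PhCO2H (20 mol%), toluene, 0 °C → rt; then 14 (37% aqueous, 3 equiv), i-PrOH, same flask, rt → 40 °C
Reagents that add atoms: none
Why: Proposed new method: the secondary amine condenses with the enal of 13 to an E-configured s-trans iminium ion, the ortho phenol adds to its β-carbon (oxa-Michael) to form O1–C2, the resulting enamine (in equilibrium with aldehyde 15 by hydrolysis) adds to the methyleneiminium ion that the same amine forms with formaldehyde, and Mannich base 16 loses the amine by β-elimination to give the C=CH2 bond and release the catalyst. The closest known reaction types are the amine-catalysed intramolecular oxa-Michael addition of phenols to enals and the amine/carboxylic-acid-catalysed α-methylenation of aldehydes with aqueous formaldehyde, run here as one iminium-then-enamine cascade in one flask. The dihydrofuran ring (O1, C2, C3, C3a, C7a) closes in the 5-exo-trig mode, the only ring closure of the step. The new stereocentre C2 is controlled by the existing C3 centre under thermodynamic control: before formaldehyde is added, ring closure is reversible by retro-oxa-Michael reaction of the enamine, so C2 should settle trans to the C3 silyloxy group (2R beside 3S), and the (R)-amine is chosen because attack anti to its diphenyl(silyloxy)methyl group on the iminium β-carbon leads to the same 2R configuration. Once the amine has left, the α-carbon is sp2 and bears no hydrogen, so 17 itself can no longer form an enamine and reopen. The step needs O-addition at the β-carbon to win over γ-deprotonation of the iminium ion (which would erase the C3 centre through a dienamine), and the five-membered transition state of the tethered phenol together with the weakly acidic benzoate buffer, free of stronger base, should secure this.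

Step 11
Reactants: 17 2-{(2R,3S)-3-(TBSO)-5-[(1R)-1-(TBSO)ethyl]-2,3-dihydro-1-benzofuran-2-yl}prop-2-enal
Product: 18 2-{(2R,3S)-3-hydroxy-5-[(1R)-1-hydroxyethyl]-2,3-dihydro-1-benzofuran-2-yl}prop-2-enal
Conditions: HF·pyridine, pyridine, THF, 0 °C → rt
Reagents that add atoms: none
Why: Fluoride-driven cleavage of both secondary silyl ethers in a pyridine-buffered medium should be mild enough to leave the two ionisable benzylic C–O bonds and the enal intact.

Step 12
Reactants: 19 tiglic acid
Product: 20 tiglic anhydride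
Conditions: tigloyl chloride (1.0 equiv), pyridine (1.05 equiv), Et2O, 0 °C → rt; filtration, evaporation
Reagents that add atoms: tigloyl chloride [(2E)-2-methylbut-2-enoyl chloride], C/C=C(\C)C(=O)Cl
Why: Nucleophilic acyl substitution of the acid chloride by the carboxylate through the N-acylpyridinium ion gives the symmetric anhydride, and pyridine is too weak a base to deprotonate the γ-methyl groups, so both E double bonds are kept.

Step 13
Reactants: 18 2-{(2R,3S)-3-hydroxy-5-[(1R)-1-hydroxyethyl]-2,3-dihydro-1-benzofuran-2-yl}prop-2-enal; 20 tiglic anhydride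
Product: 21 (1R)-1-[(2R,3S)-3-{[(2E)-2-methylbut-2-enoyl]oxy}-2-(3-oxoprop-1-en-2-yl)-2,3-dihydro-1-benzofuran-5-yl]ethyl (2E)-2-methylbut-2-enoate (target)
Conditions: 20 (4 equiv), Et3N, 4-(dimethylamino)pyridine (10 mol%), CH2Cl2, 0 °C → rt
Reagents that add atoms: none
Why: Steglich-type acyl transfer through the N-acylpyridinium ion should acylate both secondary benzylic alcohols at oxygen with retention, under basic conditions that avoid benzylic ionisation, with little catalyst and low temperature to limit conjugate addition to the methylene enal.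

**Compound list**
1 | 1-(3-bromo-4-hydroxyphenyl)ethan-1-one (3'-bromo-4'-hydroxyacetophenone) | CC(=O)c1ccc(O)c(Br)c1 | starting material
2 | 1-[3-bromo-4-(prop-2-en-1-yloxy)phenyl]ethan-1-one | CC(=O)c1ccc(OCC=C)c(Br)c1 | intermediate
3 | (1R)-1-[3-bromo-4-(prop-2-en-1-yloxy)phenyl]ethan-1-ol | C[C@@H](O)c1ccc(OCC=C)c(Br)c1 | intermediate
4 | {(1R)-1-[3-bromo-4-(prop-2-en-1-yloxy)phenyl]ethoxy}(tert-butyl)dimethylsilane | C[C@@H](O[Si](C)(C)C(C)(C)C)c1ccc(OCC=C)c(Br)c1 | intermediate
5 | {5-[(1R)-1-(TBSO)ethyl]-2-(prop-2-en-1-yloxy)phenyl}lithium | C[C@@H](O[Si](C)(C)C(C)(C)C)c1ccc(OCC=C)c([Li])c1 | intermediate (not isolated)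
6 | 5-[(1R)-1-(TBSO)ethyl]-2-(prop-2-en-1-yloxy)benzaldehyde | C[C@@H](O[Si](C)(C)C(C)(C)C)c1ccc(OCC=C)c(C=O)c1 | intermediate
7 | vinylmagnesium bromide | C=C[Mg]Br | starting material
8 | ethenyl(methyl)zinc [methyl(vinyl)zinc] | C=C[Zn]C | intermediate
9 | (1R)-1-{5-[(1R)-1-(TBSO)ethyl]-2-(prop-2-en-1-yloxy)phenyl}prop-2-en-1-ol | C=C[C@@H](O)c1cc([C@@H](C)O[Si](C)(C)C(C)(C)C)ccc1OCC=C | intermediate
10 | tert-butyl{[(1R)-1-{5-[(1R)-1-(TBSO)ethyl]-2-(prop-2-en-1-yloxy)phenyl}prop-2-en-1-yl]oxy}dimethylsilane | C=C[C@@H](O[Si](C)(C)C(C)(C)C)c1cc([C@@H](C)O[Si](C)(C)C(C)(C)C)ccc1OCC=C | intermediate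
11 | 2-[(1R)-1-(TBSO)prop-2-en-1-yl]-4-[(1R)-1-(TBSO)ethyl]phenol | C=C[C@@H](O[Si](C)(C)C(C)(C)C)c1cc([C@@H](C)O[Si](C)(C)C(C)(C)C)ccc1O | intermediate
12 | (E)-but-2-enal (crotonaldehyde) | C/C=C/C=O | starting material
13 | (2E,4R)-4-(TBSO)-4-{5-[(1R)-1-(TBSO)ethyl]-2-hydroxyphenyl}but-2-enal | O=C/C=C/[C@@H](O[Si](C)(C)C(C)(C)C)c1cc([C@@H](C)O[Si](C)(C)C(C)(C)C)ccc1O | intermediate
14 | formaldehyde | C=O | starting material
15 | 2-{(2R,3S)-3-(TBSO)-5-[(1R)-1-(TBSO)ethyl]-2,3-dihydro-1-benzofuran-2-yl}acetaldehyde | O=CC[C@H]1Oc2ccc([C@@H](C)O[Si](C)(C)C(C)(C)C)cc2[C@@H]1O[Si](C)(C)C(C)(C)C | intermediate (not isolated)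
16 | 2-{(2R,3S)-3-(TBSO)-5-[(1R)-1-(TBSO)ethyl]-2,3-dihydro-1-benzofuran-2-yl}-3-{(2R)-2-[diphenyl(trimethylsilyloxy)methyl]pyrrolidin-1-yl}propanal (both epimers at the propanal α-carbon) | O=CC(CN1CCC[C@@H]1C(O[Si](C)(C)C)(c1ccccc1)c1ccccc1)[C@H]1Oc2ccc([C@@H](C)O[Si](C)(C)C(C)(C)C)cc2[C@@H]1O[Si](C)(C)C(C)(C)C | intermediate (not isolated)
17 | 2-{(2R,3S)-3-(TBSO)-5-[(1R)-1-(TBSO)ethyl]-2,3-dihydro-1-benzofuran-2-yl}prop-2-enal | C=C(C=O)[C@H]1Oc2ccc([C@@H](C)O[Si](C)(C)C(C)(C)C)cc2[C@@H]1O[Si](C)(C)C(C)(C)C | intermediate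
18 | 2-{(2R,3S)-3-hydroxy-5-[(1R)-1-hydroxyethyl]-2,3-dihydro-1-benzofuran-2-yl}prop-2-enal | C=C(C=O)[C@H]1Oc2ccc([C@@H](C)O)cc2[C@@H]1O | intermediate
19 | (2E)-2-methylbut-2-enoic acid (tiglic acid) | C/C=C(\C)C(=O)O | starting material
20 | (2E)-2-methylbut-2-enoic anhydride (tiglic anhydride) | C/C=C(\C)C(=O)OC(=O)/C(C)=C/C | intermediate
21 | (1R)-1-[(2R,3S)-3-{[(2E)-2-methylbut-2-enoyl]oxy}-2-(3-oxoprop-1-en-2-yl)-2,3-dihydro-1-benzofuran-5-yl]ethyl (2E)-2-methylbut-2-enoate | C=C(C=O)[C@H]1Oc2ccc([C@@H](C)OC(=O)/C(C)=C/C)cc2[C@@H]1OC(=O)/C(C)=C/C | target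

**Step count and risks**
Total: 13 steps. Longest linear sequence: 11 steps (steps 1–4, 6–11, 13); steps 5 and 12 prepare reagents on side branches.

Most likely to fail:

1. Step 10 (proposed new method). Three processes could defeat it: γ-deprotonation of the iminium ion with loss of the C3 configuration; a slow Mannich step with the bulky amine, leaving the reversible oxa-Michael adduct to decompose; and conjugate addition of the amine to the product followed by β-elimination of the aryloxide, which reopens the ring. The fallback sets out from 13 and returns at 17, using two separate known operations. Enal 13 is first cyclised alone with the same amine and benzoic acid in toluene (known amine-catalysed intramolecular oxa-Michael addition), left to equilibrate, and the trans ring-closed aldehyde 15 is isolated by rapid filtration through silica. Aldehyde 15 is then methylenated with a preformed iminium salt, dimethylmethylideneammonium iodide (Eschenmoser's salt), and Et3N in CH2Cl2 at rt. This passes through the 3-(dimethylamino)propanal Mannich base F1, which loses dimethylamine to give 17. No secondary amine is then present once the methylene enal exists.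

2. Step 9. Metathesis may stall at the hindered allylic silyl ether beside the ortho-substituted arene, the phenol may deactivate the ruthenium carbene, or the alkene may simply dimerise. The fallback sets out from aldehyde 6 and returns at 13, bringing in the three enal carbons as an alkyne acetal and bypassing steps 5 to 9. Aldehyde 6 is alkynylated with 3,3-diethoxyprop-1-yne using ZnMe2 and 2,6-bis{[2-(hydroxydiphenylmethyl)pyrrolidin-1-yl]methyl}-4-methylphenol (the enantiomer that directs the alkynyl group to the Re face) in toluene, which should give the (1R)-propargylic alcohol F2. Hydroxyl-directed trans-hydroalumination with NaAlH2(OCH2CH2OMe)2 in THF should give the E-allylic alcohol F3. Silylation (TBSCl, imidazole, DMF) gives the bis-silyl ether F4, and Pd(PPh3)4/morpholine gives the phenol acetal F5. Hydrolysis of the unsaturated acetal with oxalic acid on wet silica gel in CH2Cl2 then gives 13.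

3. Step 13. The nucleophilic catalyst may add to the methylene enal and expel the C2 aryloxide, after which the released phenoxide would be acylated irreversibly; acylation of the hindered C3 hydroxyl may also be incomplete. The fallback sets out from 17 and returns at 21, masking the enal as an allylic alcohol while the esters are installed. Luche reduction of 17 (NaBH4, CeCl3·7H2O, MeOH, −40 °C) should give the allylic alcohol F6. Levulinoylation (levulinic acid, N,N'-diisopropylcarbodiimide, 4-(dimethylamino)pyridine) gives the levulinate F7. HF·pyridine in pyridine/THF gives the diol levulinate F8. Acylation with 20, Et3N and 4-(dimethylamino)pyridine, now with no Michael acceptor present, gives the bis-tiglate levulinate F9. Hydrazine acetate in pyridine/AcOH removes the levulinate selectively to give the bis-tiglate allylic alcohol F10. Oxidation with MnO2 in CH2Cl2 then gives 21.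

**Further compounds**
F1 | step 10 | 3-(dimethylamino)-2-{(2R,3S)-3-(TBSO)-5-[(1R)-1-(TBSO)ethyl]-2,3-dihydro-1-benzofuran-2-yl}propanal (both epimers at the propanal α-carbon) | CN(C)CC(C=O)[C@H]1Oc2ccc([C@@H](C)O[Si](C)(C)C(C)(C)C)cc2[C@@H]1O[Si](C)(C)C(C)(C)C
F2 | step 9 | (1R)-1-{5-[(1R)-1-(TBSO)ethyl]-2-(prop-2-en-1-yloxy)phenyl}-4,4-diethoxybut-2-yn-1-ol | CCOC(OCC)C#C[C@@H](O)c1cc([C@@H](C)O[Si](C)(C)C(C)(C)C)ccc1OCC=C
F3 | step 9 | (1R,2E)-1-{5-[(1R)-1-(TBSO)ethyl]-2-(prop-2-en-1-yloxy)phenyl}-4,4-diethoxybut-2-en-1-ol | CCOC(OCC)/C=C/[C@@H](O)c1cc([C@@H](C)O[Si](C)(C)C(C)(C)C)ccc1OCC=C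
F4 | step 9 | tert-butyl{[(1R,2E)-1-{5-[(1R)-1-(TBSO)ethyl]-2-(prop-2-en-1-yloxy)phenyl}-4,4-diethoxybut-2-en-1-yl]oxy}dimethylsilane | CCOC(OCC)/C=C/[C@@H](O[Si](C)(C)C(C)(C)C)c1cc([C@@H](C)O[Si](C)(C)C(C)(C)C)ccc1OCC=C
F5 | step 9 | 2-[(1R,2E)-1-(TBSO)-4,4-diethoxybut-2-en-1-yl]-4-[(1R)-1-(TBSO)ethyl]phenol | CCOC(OCC)/C=C/[C@@H](O[Si](C)(C)C(C)(C)C)c1cc([C@@H](C)O[Si](C)(C)C(C)(C)C)ccc1O
F6 | step 13 | 2-{(2R,3S)-3-(TBSO)-5-[(1R)-1-(TBSO)ethyl]-2,3-dihydro-1-benzofuran-2-yl}prop-2-en-1-ol | C=C(CO)[C@H]1Oc2ccc([C@@H](C)O[Si](C)(C)C(C)(C)C)cc2[C@@H]1O[Si](C)(C)C(C)(C)C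
F7 | step 13 | 2-{(2R,3S)-3-(TBSO)-5-[(1R)-1-(TBSO)ethyl]-2,3-dihydro-1-benzofuran-2-yl}prop-2-en-1-yl 4-oxopentanoate | C=C(COC(=O)CCC(C)=O)[C@H]1Oc2ccc([C@@H](C)O[Si](C)(C)C(C)(C)C)cc2[C@@H]1O[Si](C)(C)C(C)(C)C
F8 | step 13 | 2-{(2R,3S)-3-hydroxy-5-[(1R)-1-hydroxyethyl]-2,3-dihydro-1-benzofuran-2-yl}prop-2-en-1-yl 4-oxopentanoate | C=C(COC(=O)CCC(C)=O)[C@H]1Oc2ccc([C@@H](C)O)cc2[C@@H]1O
F9 | step 13 | (1R)-1-[(2R,3S)-3-{[(2E)-2-methylbut-2-enoyl]oxy}-2-{3-[(4-oxopentanoyl)oxy]prop-1-en-2-yl}-2,3-dihydro-1-benzofuran-5-yl]ethyl (2E)-2-methylbut-2-enoate | C=C(COC(=O)CCC(C)=O)[C@H]1Oc2ccc([C@@H](C)OC(=O)/C(C)=C/C)cc2[C@@H]1OC(=O)/C(C)=C/C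
F10 | step 13 | (1R)-1-[(2R,3S)-2-(3-hydroxyprop-1-en-2-yl)-3-{[(2E)-2-methylbut-2-enoyl]oxy}-2,3-dihydro-1-benzofuran-5-yl]ethyl (2E)-2-methylbut-2-enoate | C=C(CO)[C@H]1Oc2ccc([C@@H](C)OC(=O)/C(C)=C/C)cc2[C@@H]1OC(=O)/C(C)=C/C
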